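The earlier runs and the new flask were computed with constants of no real substance; scatter was added.

We have a closed, stirred vessel at constant temperature, holding starting material, other conformer and free catalyst. We want to know how target and isomer of the product A share out.

| flask | starting material | other conformer | free catalyst | remark | time |
|---|---|---|---|---|---|
| green | 0.023 M | 0.0057 M | 2.3 mM | run made earlier |  |
| grey | 0.023 M | 0.023 M | 2.3 mM | run made earlier |  |
| flask | 0.023 M | 0.0115 M | 2.3 mM |  | 15 d |

| run | time / d | target / % | isomer of the product A / % | starting material / % |
|---|---|---|---|---|
| green | 0.625 | 11.2 | 2.0 | 41.7 |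
| green | 1.67 | 11.0 | 1.5 | 24.0 |
| green | 3.00 | 10.6 | 2.0 | 13.4 |
| green | 5.00 | 11.0 | 1.6 | 6.4 |
| green | 6.00 | 11.0 | 1.2 | 4.1 |
| green | 10.0 | 11.4 | 1.9 | 0.7 |
| grey | 0.625 | 7.4 | 4.4 | 36.8 |
| grey | 1.67 | 6.9 | 4.7 | 25.3 |
| grey | 3.00 | 7.1 | 4.6 | 15.6 |
| grey | 5.00 | 7.4 | 4.4 | 6.9 |
| grey | 6.00 | 7.3 | 4.3 | 5.2 |
| grey | 10.0 | 7.2 | 4.2 | 1.2 |

(each reading ± 0.3 percentage points)

- share of target in target plus isomer of the product A at 12 min
- share of target in target plus isomer of the product A at 8.0 h
- share of target in target plus isomer of the product A at 15 d
- which of target and isomer of the product A there is more of at 15 d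

- the numbers in the tables scatter with a standard deviation of 0.3 percentage points

One thing looks contradictory. In the green run the starting material falls from 41.7 % to 0.7 %, yet the target reads 11.2 % at the start of that stretch and 11.4 % at its end.

Suppose each product forms first order in free catalyst and first order in its own substrate. Flat products beside remaining substrate then mean that catalysis was over by 0.625 d, and that the starting material leaves by a way giving neither product. Free catalyst stands in both rates, so it cancels from their ratio, however quickly it dies.

From the summed grey readings we get S = 1.63. This selectivity factor S is the target made per unit of starting material charged, over the isomer of the product A made per unit of other conformer charged. The green run, with a different charge, reads 1.61.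

The share of target is S times the starting material charge, over that product plus the other conformer charge. For this flask our reckoning gives 76.5 % at each asked time, so target leads.

The forecast gives 76 %, 76 % and 76 %, with target ahead, and reads the runs as “an early catalyst burst that dies”.

The flask gives 77.4 %, 76.2 % and 76.2 %, with target ahead.

    free catalyst + other conformer → free catalyst + isomer of the product A (k = 33.0 M⁻¹ h⁻¹)
    starting material → uncatalysed product (k = 0.0290 h⁻¹)
    starting material + free catalyst → free catalyst + target (k = 57.0 M⁻¹ h⁻¹)
    starting material ⇌ other conformer (K = 0.510, k = 0.0200 h⁻¹)
    free catalyst → spent catalyst (k = 0.820 h⁻¹)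
    target + free catalyst ⇌ isomer of the product B + free catalyst, rate k6*[free catalyst]*[target] forward; the back reaction follows from the equilibrium constant (K = 1.80, k = 10.0 M⁻¹ h⁻¹)

In this flask free catalyst has a half-life of 0.845 h, against 1.0 d for starting material by its reaction to uncatalysed product, and at 1.50 d free catalyst stands at 0 % with target at 9.40 % and uncatalysed product at 40.4 %. For the neighbour charged with 0.039 M of starting material, S gives a share of 84.7 %, and that flask stands at 83.9 % at 15 d.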